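**Retrosynthetic overview**
1. Target 21 ⇒ acylation of the C8 alcohol 20 with methacrylic anhydride.
2. 20 ⇒ C7–C8 ring closure. C7 of a 4‑bromobutenolide acts as an alkenyl‑Cr(III) β‑acylvinyl anion (an sp2 homoenolate, d3) toward the C8 aldehyde of 17. The ten‑membered ring forms last.
3. 17 ⇒ C1 aldehyde 11 by crotylboration (sets C10), hydroboration and double oxidation. 11 ⇒ ozonolysis of the prenyl group of 9.
4. 9 ⇒ C6–C7 bond plus lactone in one operation. The same carbon C7 serves a first time as a β‑acylvinyl anion, as the Mg carbenoid of dibromoacrylate 6, toward epoxy aldehyde 3.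
5. 3 ⇒ Sharpless epoxidation of nerol. 6 ⇒ ethyl bromopyruvate, KOAc and CBr4. Ring order: oxirane → butenolide → carbocycle. No protecting groups.

Assumption: germacrane locants are used (C1 ketone, C4/C5 oxirane, C6 lactone carbinol, C7=C11, C8 ester carbinol, C10 CHMe, C12 lactone C=O, C13 CH2OAc). The SMILES reads as (4S,5R,6R,8R,10S) with C3 and C6 cis on the oxirane, so the epoxide must come from a Z‑olefin (nerol).

**Step 1**
Reactants: 1 nerol
Product: 2 (2R,3S)-2,3-epoxynerol
Conditions: Ti(OiPr)4 (10 mol %), D-(−)-DET (12 mol %), TBHP, 4 Å MS, CH2Cl2, −20 °C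
Reagents that add atoms: tert-butyl hydroperoxide, CC(C)(C)OO
Why: Katsuki–Sharpless asymmetric epoxidation touches only the allylic alcohol olefin, and D-(−)-tartrate delivers oxygen to the face that sets C4 (S) and C5 (R), with the Z‑geometry carried over into the cis oxirane.

**Step 2**
Reactants: 2 (2R,3S)-2,3-epoxynerol
Product: 3 (2S,3S)-3-methyl-3-(4-methylpent-3-enyl)oxirane-2-carbaldehyde
Conditions: TEMPO (10 mol %), PhI(OAc)2, CH2Cl2, rt
Reagents that add atoms: none
Why: The oxoammonium (TEMPO/BAIB) oxidation stops at the aldehyde, leaves oxirane and olefin alone and creates no stereocentre (the CIP label at C5 changes only through priorities).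

**Step 3**
Reactants: 4 ethyl bromopyruvate
Product: 5 ethyl 3-acetoxy-2-oxopropanoate
Conditions: KOAc, DMF, 0 °C → rt
Reagents that add atoms: potassium acetate, CC(=O)[O-].[K+]
Why: SN2 displacement of the primary, α‑keto‑activated bromide by acetate installs the C13 acetate at the outset.

**Step 4**
Reactants: 5 ethyl 3-acetoxy-2-oxopropanoate
Product: 6 ethyl 2-(acetoxymethyl)-3,3-dibromoprop-2-enoate
Conditions: CBr4, PPh3, CH2Cl2, 0 °C
Reagents that add atoms: carbon tetrabromide, BrC(Br)(Br)Br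
Why: Ramirez dibromoolefination (Wittig type) attacks only the activated keto carbonyl, brings in C7, and raises no E/Z question because both new substituents are Br.

**Step 5**
Reactants: 6 ethyl 2-(acetoxymethyl)-3,3-dibromoprop-2-enoate; 3 (2S,3S)-3-methyl-3-(4-methylpent-3-enyl)oxirane-2-carbaldehyde
Product: 9 [(5S)-4-bromo-5-{(2R,3S)-3-methyl-3-(4-methylpent-3-enyl)oxiran-2-yl}-2-oxo-2,5-dihydrofuran-3-yl]methyl acetate, via magnesium carbenoid 7 (not isolated), via chloromagnesium alkoxide 8 (not isolated)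
Conditions: 6, iPrMgCl, THF, −78 °C, 30 min; then 3, −78 °C → rt; aq NH4Cl
Reagents that add atoms: none
Why: Ester‑chelation‑directed Br/Mg exchange gives the alkenylmagnesium cis to CO2Et, a β‑acylvinyl anion joining the normally electrophilic acrylate β‑carbon C7 to the aldehyde carbon C6; the cis alkoxide then lactonises, and C6 is set by Felkin–Anh/Cornforth attack anti to the oxirane C–O, reinforced by the cis C3 chain (spatially the 6R centre of the target, CIP S here because of Br).

**Step 6**
Reactants: 9 bromobutenolide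
Product: 11 [(5S)-4-bromo-5-{(2R,3S)-3-methyl-3-(3-oxopropyl)oxiran-2-yl}-2-oxo-2,5-dihydrofuran-3-yl]methyl acetate, via secondary ozonide 10 (not isolated)
Conditions: O3, CH2Cl2, −78 °C (Sudan III end point); PPh3, −78 °C → rt
Reagents that add atoms: ozone, [O-][O+]=O
Why: Ozonolysis cleaves the electron‑rich prenyl olefin, whereas the tetrasubstituted, acceptor‑ and bromine‑substituted butenolide olefin is inert; no stereocentre is touched.

**Step 7**
Reactants: 11 C1 aldehyde
Product: 13 [(5S)-4-bromo-5-{(2R,3S)-3-[(3R,4S)-3-hydroxy-4-methylhex-5-enyl]-3-methyloxiran-2-yl}-2-oxo-2,5-dihydrofuran-3-yl]methyl acetate, via pinacol borate 12 (not isolated)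
Conditions: (E)-crotyl-Bpin, (S)-TRIP phosphoric acid (5 mol %), 4 Å MS, toluene, −30 °C; aq NaHCO3
Reagents that add atoms: (E)-crotylboronic acid pinacol ester, C/C=C/CB1OC(C)(C)C(C)(C)O1
Why: Chiral‑phosphoric‑acid‑catalysed crotylboration goes through a closed chair, so the E‑boronate gives the anti adduct and the (S)‑catalyst directs Si‑face attack, which sets C10 (S); the C1 carbinol (R) is erased later, and the oxygen stays masked as a borate until the basic work‑up.

**Step 8**
Reactants: 13 homoallylic alcohol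
Product: 15 [(5S)-4-bromo-5-{(2R,3S)-3-[(3R,4S)-3,6-dihydroxy-4-methylhexyl]-3-methyloxiran-2-yl}-2-oxo-2,5-dihydrofuran-3-yl]methyl acetate, via bis-9-BBN adduct 14 (not isolated)
Conditions: 9-BBN (2.5 equiv), THF, 0 °C → rt; NaBO3·4H2O, THF/H2O, rt
Reagents that add atoms: sodium perborate, [Na+].[Na+].O[B-]1(O)OO[B-](O)(O)OO1
Why: Anti‑Markovnikov hydroboration–oxidation of the only unhindered olefin puts oxygen on C8; 9‑BBN ignores lactone, acetate, oxirane and vinyl bromide, and perborate keeps the medium nearly neutral.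

**Step 9**
Reactants: 15 1,4-diol
Product: 17 [(5S)-4-bromo-5-{(2R,3S)-3-methyl-3-[(4S)-4-methyl-3,6-dioxohexyl]oxiran-2-yl}-2-oxo-2,5-dihydrofuran-3-yl]methyl acetate, via bis(alkoxysulfonium) salt 16 (not isolated)
Conditions: (COCl)2, DMSO, CH2Cl2, −78 °C; iPr2NEt, −78 → −20 °C
Reagents that add atoms: none
Why: Swern oxidation activates both hydroxyls before any carbonyl exists, so the 1,4‑diol cannot drain through a lactol to the γ‑lactone, and C10 is not epimerised at low temperature.

**Step 10**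
Reactants: 17 keto aldehyde
Product: 20 (4S,5R,6R,8R,10S)-13-acetoxy-4,5-epoxy-8-hydroxy-1-oxogermacr-7(11)-en-12,6-olide, via alkenylchromium species 18 (not isolated), via chromium alkoxide 19 (not isolated)
Conditions: CrCl2 (4 equiv), valinol-derived oxazoline–sulfonamide ligand (4.4 equiv, antipode that delivers to the Si face), Et3N, NiCl2(2,9-dimethylphenanthroline) (10 mol %), THF, rt, 17 added by syringe pump to 2 mM
Reagents that add atoms: none
Why: In this Nozaki–Hiyama–Kishi macrocyclisation Ni(0) inserts into the activated β‑bromo‑enoate C–Br bond and hands C7 to Cr(III), a second β‑acylvinyl anion at the same carbon, which adds only to the aldehyde (ketone, lactone, acetate and oxirane are tolerated); this closes the ten‑membered ring, with C8 (R) set by the chiral Cr–sulfonamide complex.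

**Step 11**
Reactants: 20 macrocyclic alcohol
Product: 21 (4S,5R,6R,8R,10S)-13-acetoxy-4,5-epoxy-8-methacryloyloxy-1-oxogermacr-7(11)-en-12,6-olide (target)
Conditions: methacrylic anhydride, DMAP, Et3N, BHT (trace), CH2Cl2, 0 °C → rt
Reagents that add atoms: methacrylic anhydride, C=C(C)C(=O)OC(=O)C(C)=C
Why: DMAP‑catalysed (Steglich‑type) acylation proceeds with retention at C8 and pulls any transannular C1/C8 hemiketal back through the open hydroxy ketone.

**Compound list**
1 | nerol, (2Z)-3,7-dimethylocta-2,6-dien-1-ol | CC(C)=CCC/C(C)=C\CO | starting material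
2 | (2R,3S)-2,3-epoxynerol | CC(C)=CCC[C@]1(C)O[C@@H]1CO | intermediate
3 | (2S,3S)-3-methyl-3-(4-methylpent-3-enyl)oxirane-2-carbaldehyde | CC(C)=CCC[C@]1(C)O[C@@H]1C=O | intermediate
4 | ethyl bromopyruvate | CCOC(=O)C(=O)CBr | starting material
5 | ethyl 3-acetoxy-2-oxopropanoate | CCOC(=O)C(=O)COC(C)=O | intermediate
6 | ethyl 2-(acetoxymethyl)-3,3-dibromoprop-2-enoate | CCOC(=O)C(COC(C)=O)=C(Br)Br | intermediate
7 | ethyl (E)-2-(acetoxymethyl)-3-bromo-3-(chloromagnesio)prop-2-enoate (Mg cis to ester) | CCOC(=O)/C(COC(C)=O)=C(/Br)[Mg]Cl | intermediate (not isolated)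
8 | chloromagnesium alkoxide of the aldehyde adduct (C6 cis to ester) | CC(C)=CCC[C@]1(C)O[C@@H]1[C@H](O[Mg]Cl)/C(Br)=C(/COC(C)=O)C(=O)OCC | intermediate (not isolated)
9 | 4-bromobutenolide with prenyl side chain | CC(C)=CCC[C@]1(C)O[C@@H]1[C@@H]1OC(=O)C(COC(C)=O)=C1Br | intermediate
10 | secondary ozonide of 9 (trioxolane CH centre undefined) | CC1(C)OOC(CC[C@]2(C)O[C@@H]2[C@@H]2OC(=O)C(COC(C)=O)=C2Br)O1 | intermediate (not isolated)
11 | C1 aldehyde | O=CCC[C@]1(C)O[C@@H]1[C@@H]1OC(=O)C(COC(C)=O)=C1Br | intermediate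
12 | pinacol borate of 13 | C=C[C@H](C)[C@H](OB1OC(C)(C)C(C)(C)O1)CC[C@]1(C)O[C@@H]1[C@@H]1OC(=O)C(COC(C)=O)=C1Br | intermediate (not isolated)
13 | anti homoallylic alcohol (C1 R, C10 S) | C=C[C@H](C)[C@H](O)CC[C@]1(C)O[C@@H]1[C@@H]1OC(=O)C(COC(C)=O)=C1Br | intermediate
14 | C8-(9-BBN), O1-(9-BBN) adduct | B1(CC[C@H](C)[C@H](OB2C3CCCC2CCC3)CC[C@]2(C)O[C@@H]2[C@@H]2OC(=O)C(COC(C)=O)=C2Br)C2CCCC1CCC2 | intermediate (not isolated)
15 | C1,C8-diol | OCC[C@H](C)[C@H](O)CC[C@]1(C)O[C@@H]1[C@@H]1OC(=O)C(COC(C)=O)=C1Br | intermediate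
16 | bis(dimethylalkoxysulfonium) dichloride of 15 | C[S+](C)OCC[C@H](C)[C@H](O[S+](C)C)CC[C@]1(C)O[C@@H]1[C@@H]1OC(=O)C(COC(C)=O)=C1Br.[Cl-].[Cl-] | intermediate (not isolated)
17 | C1-keto C8-aldehyde | O=CC[C@H](C)C(=O)CC[C@]1(C)O[C@@H]1[C@@H]1OC(=O)C(COC(C)=O)=C1Br | intermediate
18 | C7 alkenylchromium(III) species (ligand omitted) | O=CC[C@H](C)C(=O)CC[C@]1(C)O[C@@H]1[C@@H]1OC(=O)C(COC(C)=O)=C1[Cr](Cl)Cl | intermediate (not isolated)
19 | chromium(III) alkoxide of 20 (ligand omitted) | Cl[Cr](Cl)O[C@@H]1C[C@H](C)C(=O)CC[C@]2(C)O[C@@H]2[C@@H]2OC(=O)C(COC(C)=O)=C21 | intermediate (not isolated)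
20 | 8-hydroxy macrocycle | O[C@@H]1C[C@H](C)C(=O)CC[C@]2(C)O[C@@H]2[C@@H]2OC(=O)C(COC(C)=O)=C21 | intermediate
21 | CNP0128625.1 | C=C(C)C(=O)O[C@@H]1C[C@H](C)C(=O)CC[C@]2(C)O[C@@H]2[C@@H]2OC(=O)C(COC(C)=O)=C21 | target

**Totals:** 11 steps in all. The longest linear sequence is 9 steps (1, 2, 5, 6, 7, 8, 9, 10, 11).

**Steps most likely to fail**

Step 10 is the largest risk. In 18 the lactone C6–O bond lies antiperiplanar to C7–Cr, so β‑carboxylate elimination to an allenoate may outrun ring closure. Ligand control at C8 is also untested in a macrocyclisation. The fallback sets out from 17 and swaps the polarity of the two carbons. An N‑heterocyclic carbene (thiazolium or triazolium salt, iPr2NEt, dilute THF, 40 °C) converts the C8 aldehyde into its Breslow acyl anion. This adds to C7 of the vinylogous acyl bromide and expels bromide (Stetter‑type addition–elimination) to give the 8‑oxo macrocycle F1. (S)‑Me‑CBS with catecholborane in toluene at −78 °C then reduces the more electrophilic, alkenyl‑flanked C8 ketone to the 8R alcohol, and the route is rejoined at 20.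

Step 5 may suffer from incomplete cis selectivity in the exchange, loss of the acetate to ethoxide, or a modest Felkin ratio. The fallback sets out from 3 and builds the same ring from an alkyne‑level β‑acylvinyl anion. Lithiated ethyl propiolate (LDA, THF, −78 °C) adds in the same Felkin sense to give the γ‑hydroxy ynoate F2. MgBr2·OEt2 with paraformaldehyde (CH2Cl2, 0 °C) then adds bromide at C7. The resulting allenolate takes up formaldehyde at C11 from the less hindered bromine side, and lactonisation gives the hydroxymethyl bromobutenolide F3. Ac2O/pyridine brings this back to the route at 9.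

Step 8 keeps a free C1 hydroxyl next to the acid‑labile trisubstituted oxirane, where 5‑exo closure to a tetrahydrofuran is possible. It also exposes the β‑bromobutenolide to a peroxide nucleophile. The fallback sets out from 13 and removes the hydroxyl at once. Dess–Martin periodinane with NaHCO3 gives the β,γ‑unsaturated ketone F4. A nitrite‑modified, aldehyde‑selective Wacker oxidation (PdCl2(PhCN)2, CuCl2, AgNO2, O2, tBuOH/MeNO2, rt) then oxidises the terminal carbon directly and rejoins the route at 17, bypassing 15.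

**Further compounds**
F1 | step 10 | (4S,5R,6R,10S)-13-acetoxy-4,5-epoxy-1,8-dioxogermacr-7(11)-en-12,6-olide | O=C1C[C@H](C)C(=O)CC[C@]2(C)O[C@@H]2[C@@H]2OC(=O)C(COC(C)=O)=C12
F2 | step 5 | ethyl 4-hydroxy-4-{(2R,3S)-3-methyl-3-(4-methylpent-3-enyl)oxiran-2-yl}but-2-ynoate (C6 as in 9) | CC(C)=CCC[C@]1(C)O[C@@H]1[C@H](O)C#CC(=O)OCC
F3 | step 5 | 4-bromo-3-(hydroxymethyl)-5-{(2R,3S)-3-methyl-3-(4-methylpent-3-enyl)oxiran-2-yl}furan-2(5H)-one (C6 as in 9) | CC(C)=CCC[C@]1(C)O[C@@H]1[C@@H]1OC(=O)C(CO)=C1Br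
F4 | step 8 | β,γ-unsaturated C1 ketone, (10S)-vinyl analogue of 17 | C=C[C@H](C)C(=O)CC[C@]1(C)O[C@@H]1[C@@H]1OC(=O)C(COC(C)=O)=C1Br
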